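The numbers belong to no real substance; no experiment stands behind them.

**One step.** In a one-step world substrate became intermediate and stayed there, and its peak was a plain climb. This flask gave the intermediate a way out.

common to all: free catalyst 0.8 mol%
- birch: substrate 0.050 M (fed, over 20.0 h); time 40 h; all but substrate at the start; substrate goes in evenly over 20.0 h, the run ends at 40 h
- elm: substrate 0.050 M; a single well-mixed tank run continuously and read at steady state, 40 h in it on average
- ash: substrate 0.050 M; time 40 h; a closed flask charged with all of it at once and left for 40 h
- oak: substrate 0.050 M; a single well-mixed tank run continuously and read at steady state, 120 h in it on average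

    substrate → intermediate (k1 = 0.032 h⁻¹)
    free catalyst + intermediate → free catalyst + target (k2 = 160 M⁻¹ h⁻¹)
    target → over-reaction product (k3 = 0.012 h⁻¹)
    substrate + free catalyst → spent catalyst (k4 = 0.078 M⁻¹ h⁻¹)

- the stated concentrations are those of everything mixed, before any reaction; amounts are the same in each set-up
- the feed brings no volume worth counting
- run time (birch): 40 h

* the set-up with the highest amount of intermediate at the outlet or at the end, in percent of the substrate put in ("none" if the first two lie within 2 percentage points) (birch / elm / ash / oak / none)
* amount of intermediate at the outlet or at the end, in percent of the substrate put in, birch
* amount of intermediate at the outlet or at the end, in percent of the substrate put in, elm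
* amount of intermediate at the outlet or at the end, in percent of the substrate put in, ash
* amount of intermediate at the outlet or at the end, in percent of the substrate put in, oak

**The drain.** I followed one molecule. Free catalyst dies at 0.00390 h⁻¹ with substrate as charged, slower than 0.032 h⁻¹, so I held c(free catalyst) at its charge. Then k2 times c(free catalyst) is 0.0640 h⁻¹; I call this pseudo-first-order exit rate of the intermediate the drain. It is twice the rate of entry.

**Closed flasks.** A molecule of age t is intermediate with the chance k1/(drain − k1) times the difference of the two decays. For ash that gave 20.1%. In birch the mean molecule arrived halfway through dosing, so it was younger, and I got 23.6%. By this reckoning ash peaked near 21.7 h, so expect a falling peak.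

**The tanks.** Here there were two forks: react or leave, then survive the drain or not. Multiplying those chances gave 15.8% for elm and 9.14% for oak. My pick was birch.

**The forecast.** The forecast named birch, with 24.3% for birch, 16.5% for elm, 21.5% for ash, higher than mine there, and 9.9% for oak, saying “at 40 h it is highest where substrate arrived latest”.

**The result.** The simulation gave 24.3% in birch, 16.5% in elm, 21.5% in ash and 9.91% in oak, so birch led, and my order stood.

**The comparison.** The drain of 0.0640 h⁻¹ was twice the 0.032 h⁻¹ at which substrate feeds the intermediate, and in ash the intermediate's half-life by the second step, catalyst as charged, was 11 h, short against the 40 h. Ash left for 400 h had, at that drain, 25.6 intermediate lifetimes to run, and it read 0% of intermediate.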